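**Plan**
- **Cuts.** The C13 silyl ether and the C2 and C8 esters come off first. The ylidenebutenolide ring (O1, C6, C7, C11, C12) goes back to a 2,3,4-trisubstituted furan. The C10(OH)–C1H2–C2H(O) unit goes back through a β-hydroxy enone to an isoxazoline. C1–C2 and C10–O are then cut together (retro [3+2]), followed by C5–C6, C8–C9 and C3=C4.
- **Enabling feature.** C10 is a tertiary carbinol bearing one methyl group and the ring methylene C1. C2, two bonds away, is oxygenated and attached to (Z)-C3=C4. This 1,3-O,O pattern is what a conjugated nitrile oxide (C2) leaves on a 1,1-disubstituted alkene (C10=C1). The five-membered ring fused at C6–C7 holds C5 and C8 cis and coplanar, which brings the two ends together.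
- **Forward order.** A purchased furan receives the C7 and C6 side chains. The isoxazoline and the ten-membered ring then close together. The isoxazoline is opened again, and the furan is converted into the butenolide last.
- **Stereochemistry.** C8 comes from a catalytic asymmetric methallylation. C10 is set from C8 in the cycloaddition. C2 is set from C10 by hydroxyl-directed reduction. (Z)-C3=C4 comes from a Still–Gennari olefination, and C5=C6 from the constraint of the ring.

Key step: step 12

Remark: germacrane-type locants are used. The ring is C1 (CH2), C2 (CHOAc), C3=C4 (C15 methyl), C5=C6, C7, C8 (CHO-methacryloyl), C9 (CH2), C10 (C(OH), C14 methyl). The lactone is O1, C11, C12 (C=O), C13 (CH2OH). Compounds 1, 2, 6 and 9 are taken to be purchasable.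

**Step 1**
Reactants: 1 (tert-butyldimethylsilyloxy)acetaldehyde; 2 ethyl 2-[bis(2,2,2-trifluoroethoxy)phosphoryl]propanoate
Product: 3 ethyl (Z)-4-(tert-butyldimethylsilyloxy)-2-methylbut-2-enoate
Conditions: KN(SiMe3)2, 18-crown-6, THF, −78 °C
Reagents that add atoms: none
Why: In this Still–Gennari olefination the electron-poor phosphonate makes elimination from the kinetic adduct fast, so the trisubstituted (Z)-enoate should form and fix the C3=C4 geometry.

**Step 2**
Reactants: 3 ethyl (Z)-4-(tert-butyldimethylsilyloxy)-2-methylbut-2-enoate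
Product: 4 (Z)-4-(tert-butyldimethylsilyloxy)-2-methylbut-2-en-1-ol
Conditions: iBu2AlH (2.5 equiv), CH2Cl2, −78 °C; aq. KNaC4H4O6
Reagents that add atoms: none
Why: Hydride 1,2-reduction of an enoate to the allylic alcohol at low temperature leaves the alkene geometry and the silyl ether untouched.

**Step 3**
Reactants: 4 (Z)-4-(tert-butyldimethylsilyloxy)-2-methylbut-2-en-1-ol
Product: 5 (Z)-1-bromo-4-(tert-butyldimethylsilyloxy)-2-methylbut-2-ene
Conditions: CBr4, PPh3, CH2Cl2, −20 °C
Reagents that add atoms: carbon tetrabromide, BrC(Br)(Br)Br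
Why: The Appel reaction converts a primary allylic alcohol into the bromide by SN2 displacement under neutral conditions, without allylic transposition or Z/E scrambling.

**Step 4**
Reactants: 6 furan-3,4-diyldimethanol
Product: 7 [4-(tert-butyldiphenylsilyloxymethyl)furan-3-yl]methanol
Conditions: NaH (1.0 equiv), THF, 0 °C; TBDPSCl (1.0 equiv)
Reagents that add atoms: tert-butyl(chloro)diphenylsilane, CC(C)(C)[Si](Cl)(c1ccccc1)c1ccccc1
Why: Monosilylation of a symmetrical diol through its sparingly soluble monosodium alkoxide desymmetrises C8 and C13, and the robust TBDPS group stays on C13 until the last step.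

**Step 5**
Reactants: 7 [4-(tert-butyldiphenylsilyloxymethyl)furan-3-yl]methanol
Product: 8 4-(tert-butyldiphenylsilyloxymethyl)furan-3-carbaldehyde
Conditions: MnO2, CH2Cl2, rt
Reagents that add atoms: none
Why: MnO2 oxidises heterobenzylic alcohols to aldehydes without over-oxidation and leaves the furan ring alone.

**Step 6**
Reactants: 8 4-(tert-butyldiphenylsilyloxymethyl)furan-3-carbaldehyde; 9 tributyl(2-methylallyl)stannane
Product: 10 (1R)-1-[4-(tert-butyldiphenylsilyloxymethyl)furan-3-yl]-3-methylbut-3-en-1-ol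
Conditions: (R)-BINOL (20 mol %), Ti(OiPr)4 (10 mol %), 4 Å MS, CH2Cl2, −20 °C
Reagents that add atoms: none
Why: In this Keck asymmetric methallylation the (R)-BINOL–titanium Lewis acid shields one aldehyde face, so, as with other aromatic aldehydes, the (R)-carbinol (C8) should form together with the C10=C1 alkene.

**Step 7**
Reactants: 10 (1R)-1-[4-(tert-butyldiphenylsilyloxymethyl)furan-3-yl]-3-methylbut-3-en-1-ol; 5 (Z)-1-bromo-4-(tert-butyldimethylsilyloxy)-2-methylbut-2-ene
Product: 12 (1R)-1-{2-[(Z)-4-(tert-butyldimethylsilyloxy)-2-methylbut-2-enyl]-4-(tert-butyldiphenylsilyloxymethyl)furan-3-yl}-3-methylbut-3-en-1-ol, via dilithio species 11 (not isolated)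
Conditions: n-BuLi (2.2 equiv), THF, −78 → 0 °C; then 5, −78 °C → rt
Reagents that add atoms: n-butyllithium, [Li]CCCC (lithium is held only in 11)
Why: In this alkoxide-directed ortho-lithiation the C8 alkoxide guides the base to the neighbouring α-position C6 while the TBDPS group shields C12, and the furyllithium then displaces the primary allylic bromide by SN2 with retention of the Z geometry.

**Step 8**
Reactants: 12 (the C8 alcohol from step 7)
Product: 13 C8 tert-butyldimethylsilyl ether of 12 (8R)
Conditions: TBSOTf, 2,6-lutidine, CH2Cl2, 0 °C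
Reagents that add atoms: tert-butyldimethylsilyl triflate, CC(C)(C)[Si](C)(C)OS(=O)(=O)C(F)(F)F
Why: Silylation of the hindered secondary alcohol with the silyl triflate installs the bulky group that later steers the cycloaddition and keeps a reactive acrylate out of the key step.

**Step 9**
Reactants: 13 (tris-silyl ether)
Product: 14 primary allylic alcohol (C2–OH free; C8–OTBS and C13–OTBDPS kept; 3Z,8R)
Conditions: HF·pyridine, pyridine, THF, 0 °C
Reagents that add atoms: none
Why: Buffered fluoride-mediated desilylation removes a primary allylic TBS ether faster than a hindered secondary TBS ether or a TBDPS ether.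

**Step 10**
Reactants: 14 (primary allylic alcohol)
Product: 15 (Z)-enal (C2 aldehyde; 3Z,8R)
Conditions: MnO2, CH2Cl2, rt, dark
Reagents that add atoms: none
Why: MnO2 oxidation of an allylic alcohol is neutral and heterogeneous, so the (Z)-enal should be reached without isomerisation, as in nerol-type cases.

**Step 11**
Reactants: 15 (Z)-enal
Product: 16 (Z)-enal oxime (E-aldoxime expected; its C=N geometry is of no consequence)
Conditions: NH2OH·HCl, NaOAc, EtOH, 0 °C
Reagents that add atoms: hydroxylamine hydrochloride, Cl.NO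
Why: Acetate-buffered oxime condensation proceeds by 1,2-addition at the aldehyde and is mild enough to keep the (Z)-C3=C4 bond and the silyl ethers.

**Step 12**
Reactants: 16 (Z)-enal oxime
Product: 19 furan-fused ten-membered carbocycle bridged by an isoxazoline between C2 and C10 (3Z,8R,10S; C8–OTBS; C13–OTBDPS), via hydroximoyl chloride 17 (not isolated), via nitrile oxide 18 (not isolated)
Conditions: NCS, DMF, 0 °C → rt; then syringe pump (12 h) into Et3N, toluene, 50 °C, ca. 1 mM
Reagents that add atoms: N-chlorosuccinimide, O=C1CCC(=O)N1Cl (chlorine is held only in 17)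
Why: Chlorination of the aldoxime and loss of HCl give the conjugated nitrile oxide 18, whose carbon C2 and oxygen add in one concerted suprafacial [3+2] event across the 1,1-disubstituted C10=C1 alkene, so the C1–C2 bond, the C10–O bond and the C2 oxidation level arise together. The closest known reaction type is the intramolecular nitrile oxide–alkene cycloaddition run at high dilution to give large rings that carry a bridging isoxazoline. Two rings close: the five-membered isoxazoline (C10, C1, C2, N, O) by the cycloaddition itself, and the ten-membered carbocycle C1–C10 in the endo (bridged) mode in which both alkene carbons become ring members, giving a bicyclo[7.2.1] frame. Carbon bonding to the CH2 terminus and oxygen to the substituted carbon is the intrinsic preference of 1,1-disubstituted alkenes, whereas the reverse mode would need a nine-membered ring with a quaternary carbon next to C=N; chemoselectivity is secured because the only other π-bonds are the fully substituted furan bond C6=C7 and the dipole's own C3=C4, and the methacrylate is still absent. The new stereocentre C10 is controlled by C8: the furan keeps C5 and C8 coplanar, the (Z)-C3=C4 bond folds the dipole back over C1, and one of the two remaining C8 substituents must point into the ring, so hydrogen should go inside and the bulky OTBS outside, which presents the alkene face that places the isoxazoline oxygen trans to OTBS (10S). Slow generation of 18 at about 1 mM should keep furoxan dimerisation behind ring closure.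

**Step 13**
Reactants: 19 (bridged macrocycle)
Product: 20 C8 alcohol of the bridged macrocycle (3Z,8R,10S)
Conditions: HF·pyridine, THF, 0 °C → rt
Reagents that add atoms: none
Why: Under acidic fluoride desilylation the TBS ether is far more labile than the TBDPS ether, and the furan and isoxazoline tolerate the medium.

**Step 14**
Reactants: 20 (C8 alcohol)
Product: 21 C8 methacrylate of the bridged macrocycle (3Z,8R,10S)
Conditions: methacrylic anhydride, Et3N, DMAP, CH2Cl2, 0 °C → rt
Reagents that add atoms: methacrylic anhydride, C=C(C)C(=O)OC(=O)C(C)=C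
Why: DMAP-catalysed acylation meets only one free hydroxyl group, which points to the outside of the ring, and C10–O and C2 are still masked in the isoxazoline.

**Step 15**
Reactants: 21 (C8 methacrylate)
Product: 22 macrocyclic β-hydroxy enone (C10–OH, C2=O; 3Z,8R,10R, where the C10 descriptor changes only through ligand ranking)
Conditions: Mo(CO)6, MeCN/H2O (15:1), 80 °C
Reagents that add atoms: water, O
Why: In this reductive N–O cleavage zerovalent molybdenum inserts into the weak N–O bond and the resulting β-hydroxy imine hydrolyses in situ, which removes the temporary ring without reducing alkenes, esters or the furan and leaves C10 untouched.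

**Step 16**
Reactants: 22 (β-hydroxy enone)
Product: 23 macrocyclic 1,3-anti diol (2S,3Z,8R,10S)
Conditions: Me4NBH(OAc)3, MeCN/AcOH (1:1), −30 °C
Reagents that add atoms: none
Why: In this Evans–Saksena reduction the tertiary C10–OH exchanges onto boron and hydride is delivered through a chair-like six-membered transition state with both ring bonds (C10–C9 and C2–C3) equatorial, which should give the 1,3-anti (2S) allylic alcohol by 1,2-reduction while methacrylate and furan stay inert.

**Step 17**
Reactants: 23 (diol)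
Product: 24 C2 acetate (2S,3Z,8R,10S; C10–OH free)
Conditions: Ac2O, pyridine, DMAP (cat.), CH2Cl2, 0 °C
Reagents that add atoms: acetic anhydride, CC(=O)OC(C)=O
Why: Acetylation at 0 °C takes the secondary allylic alcohol and leaves the tertiary C10–OH free.

**Step 18**
Reactants: 24 (C2 acetate)
Product: 28 C13 TBDPS ether of the target (2S,3Z,5E,8R,10S), via endoperoxide 25 (not isolated), via hydroxybutenolide 26 (not isolated), via acetoxybutenolide 27 (not isolated)
Conditions: O2, tetraphenylporphyrin (cat.), visible light, iPr2NEt, CH2Cl2, −78 °C; then Ac2O, Et3N, DMAP (cat.), −78 → 0 °C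
Reagents that add atoms: oxygen, O=O; acetic anhydride, CC(=O)OC(C)=O (acetyl is held only in 27)
Why: Singlet oxygen adds [4+2] to the electron-rich furan much faster than to the acetoxy-deactivated C3=C4 bond, the hindered amine removes the only endoperoxide hydrogen (C12–H, Kornblum–DeLaMare-type fragmentation) so that the carbonyl sits at C12 and the hydroxyl at C6, and acetylation of this hemiketal with loss of acetic acid toward the doubly activated C5–H should give the ylidenebutenolide, the ten-membered ring with its (Z)-C3=C4 bond favouring C4 and C7 cis on C5=C6.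

**Step 19**
Reactants: 28 (C13 TBDPS ether)
Product: 29 CNP0246543.1 (target)
Conditions: Bu4NF, AcOH (1:1), THF, 0 °C → rt
Reagents that add atoms: none
Why: Acetic-acid-buffered fluoride desilylation frees the primary C13–OH under nearly neutral conditions, so the acetate, the methacrylate, the tertiary alcohol and the ylidenebutenolide should survive and acyl migration should be suppressed.

**Compound list**
1 | (tert-butyldimethylsilyloxy)acetaldehyde | O=CCO[Si](C)(C)C(C)(C)C | starting material
2 | ethyl 2-[bis(2,2,2-trifluoroethoxy)phosphoryl]propanoate | CCOC(=O)C(C)P(=O)(OCC(F)(F)F)OCC(F)(F)F | starting material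
3 | ethyl (Z)-4-(tert-butyldimethylsilyloxy)-2-methylbut-2-enoate | CCOC(=O)/C(C)=C\CO[Si](C)(C)C(C)(C)C | intermediate
4 | (Z)-4-(tert-butyldimethylsilyloxy)-2-methylbut-2-en-1-ol | OC/C(C)=C\CO[Si](C)(C)C(C)(C)C | intermediate
5 | (Z)-1-bromo-4-(tert-butyldimethylsilyloxy)-2-methylbut-2-ene | BrC/C(C)=C\CO[Si](C)(C)C(C)(C)C | intermediate
6 | furan-3,4-diyldimethanol | OCc1cocc1CO | starting material
7 | [4-(tert-butyldiphenylsilyloxymethyl)furan-3-yl]methanol | OCc1cocc1CO[Si](c2ccccc2)(c3ccccc3)C(C)(C)C | intermediate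
8 | 4-(tert-butyldiphenylsilyloxymethyl)furan-3-carbaldehyde | O=Cc1cocc1CO[Si](c2ccccc2)(c3ccccc3)C(C)(C)C | intermediate
9 | tributyl(2-methylallyl)stannane | C=C(C)C[Sn](CCCC)(CCCC)CCCC | starting material
10 | (1R)-1-[4-(tert-butyldiphenylsilyloxymethyl)furan-3-yl]-3-methylbut-3-en-1-ol | C=C(C)C[C@@H](O)c1cocc1CO[Si](c2ccccc2)(c3ccccc3)C(C)(C)C | intermediate
11 | dilithio species of 10 (C8 lithium alkoxide, C6 furyllithium) | C=C(C)C[C@@H](O[Li])c1c([Li])occ1CO[Si](c2ccccc2)(c3ccccc3)C(C)(C)C | intermediate
12 | (1R)-1-{2-[(Z)-4-(tert-butyldimethylsilyloxy)-2-methylbut-2-enyl]-4-(tert-butyldiphenylsilyloxymethyl)furan-3-yl}-3-methylbut-3-en-1-ol | C=C(C)C[C@@H](O)c1c(C/C(C)=C\CO[Si](C)(C)C(C)(C)C)occ1CO[Si](c2ccccc2)(c3ccccc3)C(C)(C)C | intermediate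
13 | C8 TBS ether of 12 (8R,3Z) | C=C(C)C[C@@H](O[Si](C)(C)C(C)(C)C)c1c(C/C(C)=C\CO[Si](C)(C)C(C)(C)C)occ1CO[Si](c2ccccc2)(c3ccccc3)C(C)(C)C | intermediate
14 | C2 primary allylic alcohol (8R,3Z) | C=C(C)C[C@@H](O[Si](C)(C)C(C)(C)C)c1c(C/C(C)=C\CO)occ1CO[Si](c2ccccc2)(c3ccccc3)C(C)(C)C | intermediate
15 | (Z)-enal (8R,3Z) | C=C(C)C[C@@H](O[Si](C)(C)C(C)(C)C)c1c(C/C(C)=C\C=O)occ1CO[Si](c2ccccc2)(c3ccccc3)C(C)(C)C | intermediate
16 | (Z)-enal (E)-oxime (8R,3Z) | C=C(C)C[C@@H](O[Si](C)(C)C(C)(C)C)c1c(C/C(C)=C\C=N\O)occ1CO[Si](c2ccccc2)(c3ccccc3)C(C)(C)C | intermediate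
17 | hydroximoyl chloride (8R,3Z) | C=C(C)C[C@@H](O[Si](C)(C)C(C)(C)C)c1c(C/C(C)=C\C(Cl)=NO)occ1CO[Si](c2ccccc2)(c3ccccc3)C(C)(C)C | intermediate
18 | conjugated nitrile oxide (8R,3Z) | C=C(C)C[C@@H](O[Si](C)(C)C(C)(C)C)c1c(C/C(C)=C\C#[N+][O-])occ1CO[Si](c2ccccc2)(c3ccccc3)C(C)(C)C | intermediate
19 | furan-fused, isoxazoline-bridged ten-membered carbocycle, C8–OTBS (3Z,8R,10S) | CC(C)(C)[Si](C)(C)O[C@@H]1C[C@]3(C)CC(=NO3)/C=C(C)\Cc2occ(CO[Si](c4ccccc4)(c5ccccc5)C(C)(C)C)c21 | intermediate
20 | C8 alcohol of the bridged macrocycle (3Z,8R,10S) | O[C@@H]1C[C@]3(C)CC(=NO3)/C=C(C)\Cc2occ(CO[Si](c4ccccc4)(c5ccccc5)C(C)(C)C)c21 | intermediate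
21 | C8 methacrylate of the bridged macrocycle (3Z,8R,10S) | C=C(C)C(=O)O[C@@H]1C[C@]3(C)CC(=NO3)/C=C(C)\Cc2occ(CO[Si](c4ccccc4)(c5ccccc5)C(C)(C)C)c21 | intermediate
22 | macrocyclic β-hydroxy enone (3Z,8R,10R) | C=C(C)C(=O)O[C@@H]1C[C@@](C)(O)CC(=O)/C=C(C)\Cc2occ(CO[Si](c3ccccc3)(c4ccccc4)C(C)(C)C)c21 | intermediate
23 | macrocyclic 1,3-anti diol (2S,3Z,8R,10S) | C=C(C)C(=O)O[C@@H]1C[C@@](C)(O)C[C@H](O)/C=C(C)\Cc2occ(CO[Si](c3ccccc3)(c4ccccc4)C(C)(C)C)c21 | intermediate
24 | C2 acetate, furan stage (2S,3Z,8R,10S) | C=C(C)C(=O)O[C@@H]1C[C@@](C)(O)C[C@H](OC(C)=O)/C=C(C)\Cc2occ(CO[Si](c3ccccc3)(c4ccccc4)C(C)(C)C)c21 | intermediate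
25 | furan endoperoxide (C6/C12 peroxide bridge) | C=C(C)C(=O)O[C@@H]1C[C@@](C)(O)C[C@H](OC(C)=O)/C=C(C)\CC23OOC(O2)C(CO[Si](c4ccccc4)(c5ccccc5)C(C)(C)C)=C31 | intermediate
26 | C6-hydroxybutenolide | C=C(C)C(=O)O[C@@H]1C[C@@](C)(O)C[C@H](OC(C)=O)/C=C(C)\CC2(O)OC(=O)C(CO[Si](c3ccccc3)(c4ccccc4)C(C)(C)C)=C21 | intermediate
27 | C6-acetoxybutenolide | C=C(C)C(=O)O[C@@H]1C[C@@](C)(O)C[C@H](OC(C)=O)/C=C(C)\CC2(OC(C)=O)OC(=O)C(CO[Si](c3ccccc3)(c4ccccc4)C(C)(C)C)=C21 | intermediate
28 | C13 TBDPS ether of the target (2S,3Z,5E,8R,10S) | C=C(C)C(=O)O[C@@H]1C[C@@](C)(O)C[C@H](OC(C)=O)/C=C(C)\C=C2\OC(=O)C(CO[Si](c3ccccc3)(c4ccccc4)C(C)(C)C)=C21 | intermediate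
29 | CNP0246543.1 (2S,3Z,5E,8R,10S) | C=C(C)C(=O)O[C@@H]1C[C@@](C)(O)C[C@H](OC(C)=O)/C=C(C)\C=C2\OC(=O)C(CO)=C21 | target

Total steps: 19. Longest linear sequence: 16 (steps 4–19, or steps 1–3 followed by 7–19).

**Steps most likely to fail**

**Step 12.**
- What may go wrong:
  - Dimerisation of the nitrile oxide to furoxans, or oligomerisation, may outrun closure of the strained medium ring.
  - The furan may be chlorinated during activation of the oxime.
  - Facial selectivity at C10 may be poor.
- The fallback sets out from enal 15 and returns at 24.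
- The same C1–C2 bond would be closed by an intramolecular carbonyl-ene reaction (Me2AlCl, CH2Cl2, −78 °C, high dilution). The methallyl unit acts as ene donor toward the aluminium-bound aldehyde and gives the macrocyclic homoallylic alcohol with an exocyclic C10=C14 methylene group F1.
- Acetylation (Ac2O, pyridine) would give the C2 acetate F2.
- Mukaiyama hydration (Co(acac)2, PhSiH3, O2, THF) of the only 1,1-disubstituted alkene, with oxygen capture from the ring periphery, would give the C10 tertiary alcohol F3.
- HF·pyridine would free the C8 alcohol F4.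
- Methacrylic anhydride with DMAP would then acylate the only secondary hydroxyl group to reach 24.

**Step 18.**
- What may go wrong:
  - Singlet oxygen may attack C3=C4 in an ene reaction.
  - The free C10–OH may capture C6 across the ring.
  - Acetic acid may be lost toward the wrong C5=C6 geometry.
- The fallback sets out from 21 and returns at 28.
- The furan would be oxidised and dehydrated at the isoxazoline stage. There C10–O is tied up, C3=C4 is deactivated by conjugation with C=N, and the rigid bicycle restricts the elimination. This gives the isoxazoline-bridged ylidenebutenolide F5.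
- Mo(CO)6 in wet MeCN would then give the β-hydroxy trienone F6.
- Me4NBH(OAc)3 would give the C2,C10-diol F7.
- Ac2O with pyridine would give 28.

**Step 16.**
- What may go wrong: the conformation of the ten-membered ring may override the chair-like delivery of hydride, so that facial selectivity at C2 is poor or reversed.
- The fallback sets out from 22 and returns at 24.
- A Narasaka–Prasad reduction (Et2BOMe, NaBH4, THF/MeOH, −78 °C), with external hydride attacking the open face of the boron chelate, would give the C2 epimer of the diol F8.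
- A Mitsunobu reaction with acetic acid (PPh3, DIAD, toluene, 0 °C) would then invert C2 and install the acetate in one operation, giving 24.

**Further compounds**
F1 | step 12 | macrocyclic homoallylic alcohol with exocyclic C10=C14 methylene, C8–OTBS (2S,3Z,8R) | CC(C)(C)[Si](C)(C)O[C@@H]1CC(=C)C[C@H](O)/C=C(C)\Cc2occ(CO[Si](c3ccccc3)(c4ccccc4)C(C)(C)C)c21
F2 | step 12 | C2 acetate of F1 (2S,3Z,8R) | CC(C)(C)[Si](C)(C)O[C@@H]1CC(=C)C[C@H](OC(C)=O)/C=C(C)\Cc2occ(CO[Si](c3ccccc3)(c4ccccc4)C(C)(C)C)c21
F3 | step 12 | C10 tertiary alcohol, C8–OTBS (2S,3Z,8R,10S) | CC(C)(C)[Si](C)(C)O[C@@H]1C[C@@](C)(O)C[C@H](OC(C)=O)/C=C(C)\Cc2occ(CO[Si](c3ccccc3)(c4ccccc4)C(C)(C)C)c21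
F4 | step 12 | C8 alcohol (2S,3Z,8R,10R by ligand ranking; same spatial arrangement as 24) | O[C@@H]1C[C@@](C)(O)C[C@H](OC(C)=O)/C=C(C)\Cc2occ(CO[Si](c3ccccc3)(c4ccccc4)C(C)(C)C)c21
F5 | step 18 | isoxazoline-bridged ylidenebutenolide (3Z,5E,8R,10S) | C=C(C)C(=O)O[C@@H]1C[C@]3(C)CC(=NO3)/C=C(C)\C=C2\OC(=O)C(CO[Si](c4ccccc4)(c5ccccc5)C(C)(C)C)=C21
F6 | step 18 | β-hydroxy trienone, butenolide stage (3Z,5E,8R,10R) | C=C(C)C(=O)O[C@@H]1C[C@@](C)(O)CC(=O)/C=C(C)\C=C2\OC(=O)C(CO[Si](c3ccccc3)(c4ccccc4)C(C)(C)C)=C21
F7 | step 18 | C2,C10-diol, butenolide stage (2S,3Z,5E,8R,10S) | C=C(C)C(=O)O[C@@H]1C[C@@](C)(O)C[C@H](O)/C=C(C)\C=C2\OC(=O)C(CO[Si](c3ccccc3)(c4ccccc4)C(C)(C)C)=C21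
F8 | step 16 | C2 epimer of diol 23 (2R,3Z,8R,10S) | C=C(C)C(=O)O[C@@H]1C[C@@](C)(O)C[C@@H](O)/C=C(C)\Cc2occ(CO[Si](c3ccccc3)(c4ccccc4)C(C)(C)C)c21
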